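## Retrosynthetic overview
1. No ring is built. Rings A and A' are both bought intact as racemic α-ionone (1). The target is C2-symmetric, so one C15 half is made once and used twice.
2. Key disconnection: the C3–O bond of each ring, traced back to the allylic C3–H of 1. A ligand-controlled copper C–H benzoyloxylation gives benzoate 2, sets C3 as R and sorts C6 (trans 3R,6R kept, cis 3R,6S removed).
3. The C9–C10 bond comes from vinyl addition to the ketone of 2 (→ 3). The C11–P bond comes from allylic transposition with PPh3·HBr (→ C15 salt 4).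
4. C11=C12 and C11'=C12' come from a double Wittig reaction of two molecules of 4 with the C10 dialdehyde 5. Both benzoates are removed in the same flask.

The target is read as all-E (3R,6R,3'R,6'R)-ε,ε-carotene-3,3'-diol (lactucaxanthin). On each ring the 3-OH is trans to the C6 side chain, as in the ε-ring of lutein.

Assumption: which antipode of the BOX ligand delivers 3R cannot be predicted safely and is fixed by one test run (both antipodes are sold).

## Route

Step 1
Reactants: 1 racemic α-ionone [(E)-4-(2,6,6-trimethylcyclohex-2-en-1-yl)but-3-en-2-one]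
Product: 2 (3R,6R)-3-benzoyloxy-α-ionone [(1R,4R)-3,5,5-trimethyl-4-[(1E)-3-oxobut-1-enyl]cyclohex-2-en-1-yl benzoate; OBz trans to the side chain]
Conditions: Cu(MeCN)4PF6 (5 mol %), Ph-BOX = 2,2'-(propane-2,2-diyl)bis(4-phenyl-4,5-dihydrooxazole) (6 mol %, the antipode giving the 3R benzoate), (PhSO2)2NF (1.5 equiv), PhCO2SiMe3 (3 equiv), PhCl, 0 °C, N2, 24 h; SiO2 chromatography (trans 2 from the cis isomer)
Reagents that add atoms: trimethylsilyl benzoate, C[Si](C)(C)OC(=O)c1ccccc1
Why: Proposed new method: enantioselective copper radical-relay allylic C–H benzoyloxylation, in which the monovalent copper–BOX complex reduces (PhSO2)2NF to a copper-bound sulfonimidyl radical that abstracts the least hindered and most hydridic allylic hydrogen (C3–H; C6–H is shielded by the gem-dimethyl group and polarity-deactivated by the enone, and t-BuOOH-type radical oxidations of 1 are known to pick C3), PhCO2SiMe3 turns the divalent copper fluoride into the benzoate, the C3–C4–C5 allyl radical is captured as a trivalent allylcopper benzoate, and inner-sphere reductive elimination forms the C3–O bond at the open allyl terminus on the face fixed by the ligand (the remote C6 substituent exerts little bias of its own), so that both enantiomers of 1 receive 3R and C6 is sorted by removing the cis (3R,6S) diastereomer (at most 50 % yield of 2); the closest known reaction types are the asymmetric Kharasch–Sosnovsky acyloxylation and the copper-catalysed radical-relay allylic C–H cyanation.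

Step 2
Reactants: 2 (3R,6R)-3-benzoyloxy-α-ionone
Product: 3 (1R,4R)-4-[(1E)-3-hydroxy-3-methylpenta-1,4-dienyl]-3,5,5-trimethylcyclohex-2-en-1-yl benzoate (about 1:1 epimers at carbinol carbon C9)
Conditions: CH2=CHMgBr (1.2 equiv), THF, −78 °C, 1 h; sat. aq. NH4Cl
Reagents that add atoms: vinylmagnesium bromide, C=C[Mg]Br
Why: Grignard 1,2-addition, in which the methyl ketone of the enone reacts far faster at −78 °C than the secondary benzoate, the ring stereocentres are untouched, and the new C9 centre forms unselectively but is erased in step 3.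

Step 3
Reactants: 3 vinyl carbinol benzoate
Product: 4 [(2E,4E)-5-[(1R,4R)-4-benzoyloxy-2,6,6-trimethylcyclohex-2-en-1-yl]-3-methylpenta-2,4-dienyl]triphenylphosphonium bromide
Conditions: PPh3·HBr (1.05 equiv), CH2Cl2, 0 °C → rt, 16 h; recrystallise (CH2Cl2/EtOAc)
Reagents that add atoms: triphenylphosphine hydrobromide, [Br-].[PH+](c1ccccc1)(c1ccccc1)c1ccccc1
Why: SN1-type allylic transposition (the standard vinyl-ionol to C15 Wittig salt reaction), in which the tertiary bis-allylic carbinol ionises to a pentadienyl cation that PPh3 traps at the primary terminus, the much less basic secondary allylic benzoate stays intact under this buffered acid, and the 9E geometry is favoured thermodynamically and secured by crystallisation.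

Step 4
Reactants: 4 C15 phosphonium bromide (2.1 equiv); 5 (2E,4E,6E)-2,7-dimethylocta-2,4,6-trienedial (1.0 equiv)
Product: 9 lactucaxanthin [(all-E)-(3R,6R,3'R,6'R)-ε,ε-carotene-3,3'-diol], via C15 ylide 6 (not isolated), via C25 apo-aldehyde benzoate 7 (not isolated), via lactucaxanthin dibenzoate 8 (not isolated)
Conditions: NaOMe (5 equiv, added slowly to 4 + 5), CH2Cl2/MeOH, 0 °C → rt, N2, dark; then EtOH, reflux 3 h (Z→E), crystallise
Reagents that add atoms: none
Why: Double Wittig olefination (C15 + C10 + C15) followed by Zemplén-type transesterification, in which the E/Z mixture at the two new C11=C12 bonds equilibrates thermally to the all-E polyene, the benzoates are cleaved at the acyl–O bond so that C3 keeps its configuration, and C6 is safe because ε-rings survive methoxide at room temperature just as lutein esters survive saponification.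

## Compound list
1 | racemic α-ionone | CC(=O)/C=C/C1C(C)=CCCC1(C)C | starting material
2 | (3R,6R)-3-benzoyloxy-α-ionone | CC(=O)/C=C/[C@H]1C(C)=C[C@H](OC(=O)c2ccccc2)CC1(C)C | intermediate
3 | (3R,6R)-3-benzoyloxy-9-vinyl-α-ionol (C9 epimers) | C=CC(C)(O)/C=C/[C@H]1C(C)=C[C@H](OC(=O)c2ccccc2)CC1(C)C | intermediate
4 | C15 triphenylphosphonium bromide (2E,4E; ring 1R,4R) | [Br-].c1ccccc1[P+](c1ccccc1)(c1ccccc1)C/C=C(C)/C=C/[C@H]1C(C)=C[C@H](OC(=O)c2ccccc2)CC1(C)C | intermediate
5 | (2E,4E,6E)-2,7-dimethylocta-2,4,6-trienedial | O=C/C(C)=C/C=C/C=C(C)/C=O | starting material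
6 | C15 ylide from 4 | c1ccccc1[P+](c1ccccc1)(c1ccccc1)[CH-]/C=C(C)/C=C/[C@H]1C(C)=C[C@H](OC(=O)c2ccccc2)CC1(C)C | intermediate
7 | (3R,6R)-3-benzoyloxy-12'-apo-ε-caroten-12'-al | O=C/C(C)=C/C=C/C=C(C)/C=C/C=C(C)/C=C/[C@H]1C(C)=C[C@H](OC(=O)c2ccccc2)CC1(C)C | intermediate
8 | lactucaxanthin dibenzoate | CC1=C[C@H](OC(=O)c2ccccc2)CC(C)(C)[C@H]1/C=C/C(C)=C/C=C/C(C)=C/C=C/C=C(C)/C=C/C=C(C)/C=C/[C@H]1C(C)=C[C@H](OC(=O)c2ccccc2)CC1(C)C | intermediate
9 | lactucaxanthin, (3R,6R,3'R,6'R)-ε,ε-carotene-3,3'-diol | CC1=C[C@H](O)CC(C)(C)[C@H]1/C=C/C(C)=C/C=C/C(C)=C/C=C/C=C(C)/C=C/C=C(C)/C=C/[C@H]1C(C)=C[C@H](O)CC1(C)C | target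

## Step count and risks
Total steps: 4. Longest linear sequence: 4 (1 → 2 → 3 → 4 → 9).

**Risk 1, step 1 (the new method).**
- The sulfonimide may compete as an N-nucleophile and give C–N coupling.
- The allyl radical may be oxidised outer-sphere to the cation, which would lose ligand control.
- The mismatched 6S radical may leak into (3S,6S)-trans product and lower the ee of 2.
- The strongly acidic sulfonimide may ionise 2. The excess silyl benzoate is there to buffer it.

The fallback uses known chemistry, sets out from 1 and comes back at 2. Whole-cell hydroxylation of 1 is known to give racemic trans-3-hydroxy-α-ionone F1 with high C3 and trans selectivity. Suitable cells are Streptomyces strains or E. coli expressing a cytochrome P450 BM3 variant (air, glucose, buffer, 30 °C).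

F1 is then resolved kinetically with Pseudomonas fluorescens lipase and vinyl acetate (MTBE, 35 °C, stopped at 50 % conversion). This enzyme family acylates the 3R alcohol of the β-ring series, taking the gem-dimethyl flank as the large group. By that analogy the resolution should leave (3R,6R)-3-hydroxy-α-ionone F2 and convert the other enantiomer into (3S,6S)-3-acetoxy-α-ionone F3, which is removed on silica gel. The sense is checked by chiral HPLC and optical rotation.

If the enzyme shows the opposite sense, the ester fraction is (3R,6R)-3-acetoxy-α-ionone F4. It is methanolysed (K2CO3, MeOH) to the same F2. Benzoylation of F2 (PhCOCl, pyridine, CH2Cl2, 0 °C) gives 2.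

**Risk 2, step 3.**
- The acid may ionise the ring allylic benzoate, causing loss or scrambling of C3–O or elimination.
- The 9E/9Z salt mixture may refuse to crystallise.

The fallback sets out from 3 and comes back at 8. It replaces the acid-made phosphonium salt with a phosphonate. Compound 3 is treated with PBr3 and pyridine (Et2O, −20 °C) to give, by SN2' displacement, the (2E,4E)-C15 dienyl bromide F5. Arbuzov reaction with P(OEt)3 (80 °C) gives the diethyl C15 phosphonate F6. A double Horner–Wadsworth–Emmons reaction of F6 (2.1 equiv) with 5 (KOt-Bu, THF, −30 °C → rt) gives 8 with high E selectivity. Compound 8 is isolated and then methanolysed as in the second half of step 4.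

**Risk 3, step 4.**
- Z-rich mixtures may form.
- The ylide may attack a benzoate.
- Any (3S,6S) salt left in 4 ends up as the (3R,6R,3'S,6'S) isomer, which is very hard to remove. The ee of 4 must therefore be at least 99 % before coupling.

The fallback reverses the polarity of the coupling, sets out from 2 (and 5) and comes back at 9. Horner–Wadsworth–Emmons reaction of 2 with diethyl cyanomethylphosphonate (NaH, THF, 0 °C; 9E isomer separated on silica gel) gives (3R,6R)-3-benzoyloxy-α-ionylideneacetonitrile F7. Treatment with i-Bu2AlH (4 equiv, CH2Cl2, −78 °C; mild aqueous acid work-up) reduces the nitrile and removes the benzoate. The product is the known (3R,6R)-3-hydroxy-α-ionylideneacetaldehyde F8, whose ee can be checked and raised by crystallisation.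

In parallel, 5 is reduced (NaBH4, MeOH/THF, 0 °C) to (2E,4E,6E)-2,7-dimethylocta-2,4,6-triene-1,8-diol F9. Compound F9 is converted with PPh3·HBr (2 equiv, MeOH, rt) into the C10 bis(triphenylphosphonium) dibromide F10. A double Wittig reaction of F10 with F8 (2.1 equiv; NaOMe, CH2Cl2/MeOH, 0 °C → rt; then EtOH reflux) gives 9 directly.

## Further compounds
F1 | step 1 | racemic trans-3-hydroxy-α-ionone (both enantiomers written) | CC(=O)/C=C/[C@H]1C(C)=C[C@H](O)CC1(C)C.CC(=O)/C=C/[C@@H]1C(C)=C[C@@H](O)CC1(C)C
F2 | step 1 | (3R,6R)-3-hydroxy-α-ionone | CC(=O)/C=C/[C@H]1C(C)=C[C@H](O)CC1(C)C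
F3 | step 1 | (3S,6S)-3-acetoxy-α-ionone | CC(=O)/C=C/[C@@H]1C(C)=C[C@@H](OC(C)=O)CC1(C)C
F4 | step 1 | (3R,6R)-3-acetoxy-α-ionone | CC(=O)/C=C/[C@H]1C(C)=C[C@H](OC(C)=O)CC1(C)C
F5 | step 3 | (1R,4R)-4-[(1E,3E)-5-bromo-3-methylpenta-1,3-dienyl]-3,5,5-trimethylcyclohex-2-en-1-yl benzoate | BrC/C=C(C)/C=C/[C@H]1C(C)=C[C@H](OC(=O)c2ccccc2)CC1(C)C
F6 | step 3 | diethyl [(2E,4E)-5-[(1R,4R)-4-benzoyloxy-2,6,6-trimethylcyclohex-2-en-1-yl]-3-methylpenta-2,4-dienyl]phosphonate | CCOP(=O)(OCC)C/C=C(C)/C=C/[C@H]1C(C)=C[C@H](OC(=O)c2ccccc2)CC1(C)C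
F7 | step 4 | (3R,6R)-3-benzoyloxy-α-ionylideneacetonitrile (2E,4E) | N#C/C=C(C)/C=C/[C@H]1C(C)=C[C@H](OC(=O)c2ccccc2)CC1(C)C
F8 | step 4 | (3R,6R)-3-hydroxy-α-ionylideneacetaldehyde (2E,4E) | O=C/C=C(C)/C=C/[C@H]1C(C)=C[C@H](O)CC1(C)C
F9 | step 4 | (2E,4E,6E)-2,7-dimethylocta-2,4,6-triene-1,8-diol | OC/C(C)=C/C=C/C=C(C)/CO
F10 | step 4 | (2E,4E,6E)-2,7-dimethylocta-2,4,6-triene-1,8-diylbis(triphenylphosphonium) dibromide | [Br-].[Br-].c1ccccc1[P+](c1ccccc1)(c1ccccc1)C/C(C)=C/C=C/C=C(C)/C[P+](c1ccccc1)(c1ccccc1)c1ccccc1
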